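## Plan

- **Cuts, in retrosynthetic order:** the C2=C3 unsaturation of ring C (back to the isoflavanone), the C2–C3 bond, the C4–C4a acyl–aryl bond, and last the O–prenyl bonds of ring B.
- **Enabling feature:** in ring C, C2 is an unsubstituted CH bonded only to C3 and O1, so the O1–C2 unit is a disguised aryl OCH3. A 2,4,6-trimethoxyphenyl ketone carries two identical ortho OCH3 groups. One becomes O1–C2, the other stays as the C5 methoxy group, and the para one becomes the C7 methoxy group.
- **Forward:** rings A and B are bought as arenes. Ring B is prenylated, and its acetic acid side chain (C3, C4) is joined to ring A by a Weinreb ketone synthesis. C3 then receives a diazo group, and ring C is closed last by rhodium carbene C–H insertion and dehydrogenated.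
- **Stereochemistry:** the target has none. C3 of the isoflavanone and of its selenide forms as a racemate and is flattened in the final elimination.

Key step: step 5

Assumption: chromone numbering (O1, C2, C3, C4, C4a, C5–C8, C8a) is used for all intermediates, prenyl means 3-methylbut-2-en-1-yl, and racemic compounds are drawn as one enantiomer.

## Route

Step 1
Reactants: 1 3,4-dihydroxyphenylacetic acid; 2 prenyl bromide (1-bromo-3-methylbut-2-ene)
Product: 3 prenyl 2-[3,4-bis(prenyloxy)phenyl]acetate
Conditions: 2 (3.5 equiv), K2CO3 (4 equiv), DMF, rt, under Ar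
Reagents that add atoms: prenyl bromide (2), CC(C)=CCBr
Why: Williamson etherification of both phenoxides and SN2 O-alkylation of the carboxylate by a reactive allylic bromide run together in a polar aprotic solvent, where O-alkylation should dominate over C-prenylation and exclusion of air protects the catechol.

Step 2
Reactants: 3 prenyl 2-[3,4-bis(prenyloxy)phenyl]acetate; 4 N,O-dimethylhydroxylamine hydrochloride
Product: 5 2-[3,4-bis(prenyloxy)phenyl]-N-methoxy-N-methylacetamide
Conditions: 4 (1.5 equiv), i-PrMgCl (3 equiv), THF, −20 to 0 °C
Reagents that add atoms: N,O-dimethylhydroxylamine hydrochloride (4), CNOC.Cl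
Why: Direct ester aminolysis by the chloromagnesium amide made from 4 and i-PrMgCl is an established one-step entry to Weinreb amides from enolisable esters, it spares a separate saponification and coupling, and it leaves aryl prenyl ethers untouched.

Step 3
Reactants: 5 2-[3,4-bis(prenyloxy)phenyl]-N-methoxy-N-methylacetamide; 6 1,3,5-trimethoxybenzene
Product: 9 2-[3,4-bis(prenyloxy)phenyl]-1-(2,4,6-trimethoxyphenyl)ethanone, via 2-lithio-1,3,5-trimethoxybenzene 7 (not isolated), via lithium hemiaminal adduct 8 (not isolated)
Conditions: 6 (1.5 equiv), n-BuLi (1.4 equiv), THF, 0 °C to rt; then 5, −78 to 0 °C; aqueous quench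
Reagents that add atoms: 1,3,5-trimethoxybenzene (6), COc1cc(OC)cc(OC)c1
Why: Directed ortho-lithiation between two methoxy groups gives 7 as the only aryllithium, and the Weinreb ketone synthesis stops at the ketone because the N-methoxy-chelated adduct 8 survives until the quench, the low temperature favouring addition over removal of a benzylic proton.

Step 4
Reactants: 9 2-[3,4-bis(prenyloxy)phenyl]-1-(2,4,6-trimethoxyphenyl)ethanone; 10 4-acetamidobenzenesulfonyl azide
Product: 11 2-diazo-2-[3,4-bis(prenyloxy)phenyl]-1-(2,4,6-trimethoxyphenyl)ethanone
Conditions: 10 (1.3 equiv), DBU (1.5 equiv), MeCN, 0 °C to rt, dark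
Reagents that add atoms: 4-acetamidobenzenesulfonyl azide (10), CC(=O)Nc1ccc(cc1)S(=O)(=O)N=[N+]=[N-]
Why: In this Regitz diazo transfer DBU enolises the CH2 group activated by both the ketone and ring B, the enolate adds to the terminal azide nitrogen, and the adduct collapses to diazoketone and sulfonamide, a direct transfer that is established for benzyl ketones and aryl acetates.

Step 5
Reactants: 11 2-diazo-2-[3,4-bis(prenyloxy)phenyl]-1-(2,4,6-trimethoxyphenyl)ethanone
Product: 12 (±)-3-[3,4-bis(prenyloxy)phenyl]-5,7-dimethoxychroman-4-one
Conditions: Rh2(O2CCPh3)4 (1 mol %), 4 Å MS, CH2Cl2, reflux, slow addition of 11 (final 0.005 M)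
Reagents that add atoms: none
Why: Rh2(O2CCPh3)4 displaces N2 from 11 to give an electrophilic rhodium carbene at C3, flanked by ring B as donor and the C4 carbonyl as acceptor, and this carbene inserts into a C–H bond of a neighbouring OCH3 group in one concerted event in which hydride moves to C3 while C2–C3 forms, the developing positive charge at C2 being carried by the O1 lone pair. The closest known reaction type is the intramolecular rhodium carbene C–H insertion alpha to the ether oxygen of 2-alkoxyaryl diazoketones, which delivers chroman-4-ones, and donor/acceptor carbenes are known to accept the unhindered C–H bonds of methyl ethers; the pairing of an aryl-substituted diazoketone with an OCH3 group is the less explored variant. Ring C closes by 1,6-insertion through a six-membered transition state that contains C3, C4, C4a, C8a, O1 and C2. The new C3 stereocentre is uncontrolled, since substrate and catalyst are achiral, so 12 should form as a racemate, which costs nothing because C3 becomes trigonal again in step 7. The step needs chemoselectivity over the five-membered oxonium ylide, over Wolff rearrangement and over bimolecular reaction at the prenyl groups: ylide formation can revert and a methyl group is a reluctant migrant, the donor aryl group and the bulky triphenylacetate ligands slow aryl migration and intermolecular approach, the two ortho substituents twist the aroyl group out of the carbonyl plane and so park an OCH3 group next to the carbene, and slow addition keeps 11 dilute. Site selectivity is not an issue, because the two ortho OCH3 groups are related by symmetry and the para one cannot reach C3.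

Step 6
Reactants: 12 (±)-3-[3,4-bis(prenyloxy)phenyl]-5,7-dimethoxychroman-4-one; 13 benzeneselenenyl chloride
Product: 15 (±)-3-[3,4-bis(prenyloxy)phenyl]-5,7-dimethoxy-3-(phenylselanyl)chroman-4-one, via lithium enolate 14 (not isolated)
Conditions: LiN(SiMe3)2 (1.1 equiv), THF, −78 °C; then 13 (1.1 equiv), −78 °C
Reagents that add atoms: benzeneselenenyl chloride (13), Cl[Se]c1ccccc1
Why: In this enolate selenenylation C3 is the only enolisable position and is acidified by the ketone and ring B, the lithium enolate should capture PhSeCl at −78 °C far faster than the prenyl alkenes can and is too cold to open ring C by loss of the O1 phenoxide, and the planar enolate gives the quaternary C3 centre as a racemate.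

Step 7
Reactants: 15 (±)-3-[3,4-bis(prenyloxy)phenyl]-5,7-dimethoxy-3-(phenylselanyl)chroman-4-one
Product: 17 glabrescione B (3-[3,4-bis(prenyloxy)phenyl]-5,7-dimethoxychromen-4-one), via selenoxide 16 (not isolated)
Conditions: mCPBA (1.0 equiv), CH2Cl2, −78 °C; then i-Pr2NH (2 equiv), −78 °C to rt
Reagents that add atoms: none
Why: In this selenoxide syn-elimination one equivalent of peracid at −78 °C oxidises selenium much faster than a trisubstituted alkene, the selenoxide has beta-hydrogens only at C2 and so can eliminate in one direction only, the amine takes up PhSeOH before it can add to the prenyl groups, and the C3 stereocentre disappears as the 4-pyranone forms.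

## Compound list

| No. | Name | SMILES | Role |
|---|---|---|---|
| 1 | 3,4-dihydroxyphenylacetic acid | O=C(O)Cc1ccc(O)c(O)c1 | starting material |
| 2 | prenyl bromide | CC(C)=CCBr | starting material |
| 3 | prenyl 2-[3,4-bis(prenyloxy)phenyl]acetate | CC(C)=CCOC(=O)Cc1ccc(OCC=C(C)C)c(OCC=C(C)C)c1 | intermediate |
| 4 | N,O-dimethylhydroxylamine hydrochloride | CNOC.Cl | starting material |
| 5 | 2-[3,4-bis(prenyloxy)phenyl]-N-methoxy-N-methylacetamide | CON(C)C(=O)Cc1ccc(OCC=C(C)C)c(OCC=C(C)C)c1 | intermediate |
| 6 | 1,3,5-trimethoxybenzene | COc1cc(OC)cc(OC)c1 | starting material |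
| 7 | 2-lithio-1,3,5-trimethoxybenzene (not isolated) | COc1cc(OC)c([Li])c(OC)c1 | intermediate |
| 8 | lithium hemiaminal adduct of 7 and 5 (racemic, one enantiomer drawn, not isolated) | COc1cc(OC)c(c(OC)c1)[C@@]([O-])(Cc1ccc(OCC=C(C)C)c(OCC=C(C)C)c1)N(C)OC.[Li+] | intermediate |
| 9 | 2-[3,4-bis(prenyloxy)phenyl]-1-(2,4,6-trimethoxyphenyl)ethanone | COc1cc(OC)c(C(=O)Cc2ccc(OCC=C(C)C)c(OCC=C(C)C)c2)c(OC)c1 | intermediate |
| 10 | 4-acetamidobenzenesulfonyl azide | CC(=O)Nc1ccc(cc1)S(=O)(=O)N=[N+]=[N-] | starting material |
| 11 | 2-diazo-2-[3,4-bis(prenyloxy)phenyl]-1-(2,4,6-trimethoxyphenyl)ethanone | COc1cc(OC)c(C(=O)C(=[N+]=[N-])c2ccc(OCC=C(C)C)c(OCC=C(C)C)c2)c(OC)c1 | intermediate |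
| 12 | (±)-3-[3,4-bis(prenyloxy)phenyl]-5,7-dimethoxychroman-4-one (racemic, one enantiomer drawn) | COc1cc(OC)c2c(c1)OC[C@@H](c1ccc(OCC=C(C)C)c(OCC=C(C)C)c1)C2=O | intermediate |
| 13 | benzeneselenenyl chloride | Cl[Se]c1ccccc1 | starting material |
| 14 | lithium enolate of 12 (not isolated) | COc1cc(OC)c2c(c1)OCC(c1ccc(OCC=C(C)C)c(OCC=C(C)C)c1)=C2[O-].[Li+] | intermediate |
| 15 | (±)-3-[3,4-bis(prenyloxy)phenyl]-5,7-dimethoxy-3-(phenylselanyl)chroman-4-one (racemic, one enantiomer drawn) | COc1cc(OC)c2c(c1)OC[C@@]([Se]c1ccccc1)(c1ccc(OCC=C(C)C)c(OCC=C(C)C)c1)C2=O | intermediate |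
| 16 | selenoxide of 15 (racemic at C3, one enantiomer drawn, both configurations at selenium, not isolated) | COc1cc(OC)c2c(c1)OC[C@@]([Se](=O)c1ccccc1)(c1ccc(OCC=C(C)C)c(OCC=C(C)C)c1)C2=O | intermediate |
| 17 | glabrescione B | COc1cc(OC)c2c(=O)c(-c3ccc(OCC=C(C)C)c(OCC=C(C)C)c3)coc2c1 | target |

## Step count and risks

Total step count: 7.
Longest linear sequence: 7 (1 → 3 → 5 → 9 → 11 → 12 → 15 → 17). Ring A enters in step 3 without steps of its own.

Steps most likely to fail:

1. **Step 5.**
   - **Risk:** The carbene may be consumed before it reaches the C–H bond. It could be captured by the ortho oxygen lone pair, followed by methyl shift or demethylation. Ring A could migrate to the carbene carbon. Bimolecular insertion or cyclopropanation could occur at prenyl groups. All of these are helped by the low intrinsic reactivity of a primary C–H bond.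
   - **Fallback:** C2 is brought in as a formyl equivalent and the prenyl groups are added last.
   - **Course:** The fallback sets out from 1, which is heated with commercial 3,5-dimethoxyphenol in BF3·OEt2 (Friedel–Crafts acylation ortho to the free phenol) to give 2-(3,4-dihydroxyphenyl)-1-(2-hydroxy-4,6-dimethoxyphenyl)ethanone F1. DMF, MsCl and BF3·OEt2 then formylate the activated CH2 group, and the 2-hydroxy group closes ring C with loss of dimethylamine, giving 3-(3,4-dihydroxyphenyl)-5,7-dimethoxychromen-4-one F2. Williamson etherification of both catechol hydroxy groups with 2 and K2CO3 in acetone comes back to the route at 17.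

2. **Step 3.**
   - **Risk:** Proton transfer may outrun addition. The hindered, strongly basic aryllithium can remove a benzylic proton next to the amide carbonyl, which returns the amide unchanged on quench.
   - **Fallback:** The C4–C4a bond is made by electrophilic aromatic substitution before any acid-labile prenyl ether is present.
   - **Course:** The fallback sets out from 1 and 6, which are joined by Friedel–Crafts acylation in warm BF3·OEt2 to give 2-(3,4-dihydroxyphenyl)-1-(2,4,6-trimethoxyphenyl)ethanone F3. The two phenols are far more acidic than the ketone CH2 group, so they are alkylated selectively with 2 and K2CO3 in acetone. This comes back to the route at 9 and makes steps 1 and 2 unnecessary.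

3. **Step 6.**
   - **Risk:** The enolate may open ring C by expelling the O1 phenoxide (retro-oxa-Michael), or the selenium electrophile may add to the electron-rich prenyl alkenes.
   - **Fallback:** Dehydrogenation without a strong base and without selenium.
   - **Course:** The fallback sets out from 12, which is enolised softly with Me3SiOTf and Et3N in CH2Cl2 at 0 °C to give 3-[3,4-bis(prenyloxy)phenyl]-5,7-dimethoxy-4-(trimethylsilyloxy)-2H-chromene F4. Saegusa–Ito oxidation with one equivalent of Pd(OAc)2 in MeCN at rt then removes the C2 hydrogen by beta-hydride elimination. This comes back to the route at 17 and bypasses step 7. The full equivalent of the divalent palladium salt and the low temperature limit exposure of the prenyl aryl ethers to zerovalent palladium.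

## Further compounds

F1 | step 5 | 2-(3,4-dihydroxyphenyl)-1-(2-hydroxy-4,6-dimethoxyphenyl)ethanone | COc1cc(O)c(C(=O)Cc2ccc(O)c(O)c2)c(OC)c1
F2 | step 5 | 3-(3,4-dihydroxyphenyl)-5,7-dimethoxychromen-4-one | COc1cc(OC)c2c(=O)c(-c3ccc(O)c(O)c3)coc2c1
F3 | step 3 | 2-(3,4-dihydroxyphenyl)-1-(2,4,6-trimethoxyphenyl)ethanone | COc1cc(OC)c(C(=O)Cc2ccc(O)c(O)c2)c(OC)c1
F4 | step 6 | 3-[3,4-bis(prenyloxy)phenyl]-5,7-dimethoxy-4-(trimethylsilyloxy)-2H-chromene | COc1cc(OC)c2c(c1)OCC(c1ccc(OCC=C(C)C)c(OCC=C(C)C)c1)=C2O[Si](C)(C)C
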